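Readings and results are calculated from invented constants.

Product is the quantity to watch: in the elm run it crawls to 0.0050 M by 8.1 min, then reaches 0.0360 M by 19 min. The curve bends upward, the shape of autocatalysis.

| setting | oak | birch | alder | elm | maple |
|---|---|---|---|---|---|
| substrate | 0.0500 M | 0.0250 M | 0.0250 M | 0.0500 M | 0.0500 M |
| free catalyst | 2.50 × 10⁻⁴ M | 2.50 × 10⁻⁴ M | 2.50 × 10⁻⁴ M | 1.30 × 10⁻⁴ M | 5.40 × 10⁻⁵ M |
| time |  |  |  |  | 19 min |

- oak run (time / min: [product] / M): 2.7: 0.0032; 5.4: 0.0079; 8.1: 0.0167; 11: 0.0283; 14: 0.0395; 16: 0.0446; 19: 0.0487
- birch run (time / min: [product] / M): 2.7: 0.0040; 5.4: 0.0084; 8.1: 0.0134; 11: 0.0178; 14: 0.0219; 16: 0.0230; 19: 0.0237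
- alder run (time / min: [product] / M): 2.7: 0.0043; 5.4: 0.0086; 8.1: 0.0135; 11: 0.0179; 14: 0.0209; 16: 0.0231; 19: 0.0240
- elm run (time / min: [product] / M): 2.7: 7 × 10⁻⁴; 5.4: 0.0021; 8.1: 0.0050; 11: 0.0105; 14: 0.0190; 16: 0.0261; 19: 0.0360

(readings scatter by 3 × 10⁻⁴ M)

- apparent order in [free catalyst] of the starting rate, round the charge of the oak run (the rate where two percent of its substrate have turned into product)
- apparent order in [substrate] of the starting rate, round the charge of the oak run (the rate where two percent of its substrate have turned into product) (one fixed amount of product, the same in the runs compared)
- the birch run starts with 0.0250 M less of substrate than the oak run, and with no product. Compared where both hold the same amount of substrate, once fifteen percent of what the birch run was charged with has turned into product, is the birch run faster, slower or alike (within a tenth)?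
- product in the maple run at 19 min, as a share of the substrate charged

- Overall: substrate -> product, with free catalyst as catalyst.
- Constant volume, constant temperature.
- Bound and free are read together.
- An order is taken over about fifteen percent of the charge, up and down.

The maple run is asked at a low catalyst charge, and the substrate charge of the elm run is the same as its own. The useful measure of such a curve is the odds:

odds = c_product / (charged c_substrate − c_product)

The elm odds grow at about 0.284 min⁻¹ from 11 min to 19 min. If growth per minute is taken to hang on the substrate charge and not on the catalyst charge, flasks with equal substrate charge keep a fixed ratio of odds at equal time, and the catalyst charge shows up as a head start. The elm odds at 19 min are 2.57.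

Two extremes can be reckoned for the maple run. With no self-feeding and rate proportional to catalyst, the first elm slope gives:

share = 4.09%

With full self-feeding and a head start proportional to catalyst, the odds become 1.07:

share = 51.7%

The upward bend rules out the first extreme. The second fails too: at 8.1 min the oak odds are 0.502 and the elm odds 0.111, a ratio larger than the catalyst ratio. Expressed as a power of that catalyst ratio, the reading is 2.30, the head-start order: the power of the catalyst ratio that gives the ratio of odds at equal time and equal substrate charge. Carried to the maple run, it gives odds of 0.339, so this reckoning commits to 25.3%.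

The forecast differs from that share. It gave 1.4, −0.7, slower and 18%, on the ground that “substrate holds back the catalyst and product relieves this”.

The simulation gives 1.5, −0.33, slower and 27.3%.

    free catalyst + substrate ⇌ catalyst-substrate complex, settled at all times (198.0 L mol⁻¹)
    catalyst-substrate complex + free catalyst → product + 2 free catalyst (1.434 × 10⁵ L mol⁻¹ min⁻¹)
    free catalyst → spent catalyst (0.1824 min⁻¹)
    substrate + product → 2 product (5.340 L mol⁻¹ min⁻¹)

In the maple run, the fast binding leaves 9.17% of the charged catalyst free at the start, and catalyst-substrate complex with free catalyst makes product there at 3.48 × 10⁻⁵ M min⁻¹. Substrate with product matches that starting rate once c_product reaches 1.30 × 10⁻⁴ M, and at 19 min this step runs faster than that starting rate, at 0.00265 M min⁻¹. The maple run then holds 27.3% of its substrate charge as product, odds of 0.376, which against the elm run is a head-start order of 2.19.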